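**Retrosynthetic overview**
1. Target 32 comes from macrocyclic alcohol 29 by O8 methacrylation, O9 desilylation and O9 acetylation.
2. The ten-membered carbocycle is closed last at C4=C5 by ring-closing metathesis of vinyl lactone / isopropenyl-furanone 28; the 3,10-oxygen bridge allows only the Z alkene.
3. The C7–C8 bond and the α-methylene ester come from an intermolecular indium Barbier allylation of aldehyde 17 (fragment A) with (Z)-allylic bromide 25 (fragment B), followed by 6,12-lactonisation.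
4. Fragment A: furanone by gold-catalysed cyclisation of an α′-hydroxy ynone; C9/C10 from Sharpless epoxidation and epoxy-urethane opening. Fragment B: (R)-but-3-ene-1,2-diol, vinylalumination, SN2′ bromination.
5. Ring order: furanone first, γ-lactone second, ten-membered ring last.

Assumption: atom labels C1–C15 follow germacrane numbering; the SMILES is read as 4Z,6R,7S,8S,9S,10S. The stereochemical outcome of step 19 is predicted from transition-state models, not from a direct precedent.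

**Fragment A**

Step 1
Reactants: 1 3-methylbut-2-en-1-ol (prenol)
Product: 2 1-methoxy-4-{[(3-methylbut-2-en-1-yl)oxy]methyl}benzene (prenyl PMB ether)
Conditions: NaH, PMBCl, Bu4NI (cat.), THF, 0 °C → rt
Reagents that add atoms: 4-methoxybenzyl chloride COc1ccc(CCl)cc1
Why: Williamson ether synthesis on a primary allylic alkoxide; the PMB ether is later removed oxidatively without touching silyl ethers.

Step 2
Reactants: 2 prenyl PMB ether
Product: 3 (2E)-4-[(4-methoxybenzyl)oxy]-2-methylbut-2-en-1-ol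
Conditions: SeO2 (0.5 equiv), t-BuOOH, salicylic acid (cat.), CH2Cl2, 0 °C → rt
Reagents that add atoms: tert-butyl hydroperoxide CC(C)(C)OO
Why: Riley allylic oxidation (ene reaction then [2,3]-shift) of the gem-dimethyl alkene hydroxylates the E-methyl group, so C1 ends up trans to C8.

Step 3
Reactants: 3 (E)-allylic alcohol
Product: 4 [(2S,3S)-3-{[(4-methoxybenzyl)oxy]methyl}-2-methyloxiran-2-yl]methanol
Conditions: Ti(OiPr)4 (10 mol %), diethyl L-(+)-tartrate (12 mol %), t-BuOOH, 4 Å MS, CH2Cl2, −20 °C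
Reagents that add atoms: tert-butyl hydroperoxide CC(C)(C)OO
Why: Sharpless asymmetric epoxidation; the L-(+)-tartrate catalyst gives the (2S,3S)-epoxide, which fixes C9 (kept) and prepares C10 for inversion.

Step 4
Reactants: 4 epoxy alcohol
Product: 5 [(2S,3S)-3-{[(4-methoxybenzyl)oxy]methyl}-2-methyloxiran-2-yl]methyl N-phenylcarbamate
Conditions: PhNCO, Et3N (cat.), CH2Cl2, rt
Reagents that add atoms: phenyl isocyanate O=C=Nc1ccccc1
Why: Carbamoylation of the primary alcohol installs an internal oxygen nucleophile for regio- and stereospecific epoxide opening.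

Step 5
Reactants: 5 epoxy carbamate
Product: 7 (4R)-4-{(1S)-1-hydroxy-2-[(4-methoxybenzyl)oxy]ethyl}-4-methyl-1,3-dioxolan-2-one, via iminocarbonate 6 (not isolated)
Conditions: BF3·OEt2 (30 mol %), Et2O, −20 °C; then 1 M aq H2SO4, THF, rt
Reagents that add atoms: water O
Why: Epoxy-urethane cyclisation: the carbamate carbonyl oxygen opens the epoxide 5-exo at the tertiary carbon with inversion at C10 while C9 keeps the epoxide oxygen (erythro C9/C10 pattern), and hydrolysis of the iminocarbonate leaves a cyclic carbonate that differentiates the three hydroxyls.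

Step 6
Reactants: 7 hydroxy carbonate
Product: 8 (4R)-4-{(1S)-1-[(tert-butyldimethylsilyl)oxy]-2-[(4-methoxybenzyl)oxy]ethyl}-4-methyl-1,3-dioxolan-2-one
Conditions: TBSOTf, 2,6-lutidine, CH2Cl2, 0 °C
Reagents that add atoms: tert-butyldimethylsilyl triflate CC(C)(C)[Si](C)(C)OS(=O)(=O)C(F)(F)F
Why: Silylation of the only free hydroxyl; the bulky non-chelating TBS ether later enforces Felkin–Anh addition at C8.

Step 7
Reactants: 8 silyl carbonate
Product: 9 (2R,3S)-3-[(tert-butyldimethylsilyl)oxy]-4-[(4-methoxybenzyl)oxy]-2-methylbutane-1,2-diol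
Conditions: K2CO3 (cat.), MeOH, 0 °C
Reagents that add atoms: none
Why: Transesterification of the cyclic carbonate frees the primary C1 and tertiary C10 hydroxyls at a temperature where the hindered TBS ether does not migrate.

Step 8
Reactants: 9 diol
Product: 10 (2S,3S)-3-[(tert-butyldimethylsilyl)oxy]-2-hydroxy-4-[(4-methoxybenzyl)oxy]-2-methylbutanal
Conditions: IBX, DMSO, rt
Reagents that add atoms: none
Why: IBX oxidation takes the primary alcohol to the aldehyde without glycol cleavage and leaves the tertiary alcohol alone.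

Step 9
Reactants: 10 hydroxy aldehyde; 11 2-methylbut-1-en-3-yne
Product: 13 (6R,7S)-7-[(tert-butyldimethylsilyl)oxy]-8-[(4-methoxybenzyl)oxy]-2,6-dimethyloct-1-en-3-yne-5,6-diol (C5 epimers), via lithium acetylide 12 (not isolated)
Conditions: 11 (2.5 equiv), n-BuLi (2.4 equiv), THF, −78 °C; then 10, −78 → 0 °C; H2O
Reagents that add atoms: none
Why: Acetylide 1,2-addition to the aldehyde (one equivalent deprotonates the tertiary hydroxyl); the new carbinol centre is oxidised away in the next step.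

Step 10
Reactants: 13 propargylic diol
Product: 14 (6S,7S)-7-[(tert-butyldimethylsilyl)oxy]-6-hydroxy-8-[(4-methoxybenzyl)oxy]-2,6-dimethyloct-1-en-3-yn-5-one
Conditions: IBX, DMSO, rt
Reagents that add atoms: none
Why: IBX oxidation of the secondary propargylic alcohol gives the α′-hydroxy ynone, again without cleaving the 1,2-diol.

Step 11
Reactants: 14 α′-hydroxy ynone
Product: 15 (2S)-2-{(1S)-1-[(tert-butyldimethylsilyl)oxy]-2-[(4-methoxybenzyl)oxy]ethyl}-2-methyl-5-(prop-1-en-2-yl)furan-3(2H)-one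
Conditions: Ph3PAuNTf2 (5 mol %), toluene, rt
Reagents that add atoms: none
Why: Gold-catalysed 5-endo-dig oxa-cyclisation (intramolecular oxa-Michael addition of the tertiary C10 hydroxyl to the activated ynone) forms the 3(2H)-furanone; C10 is not touched.

Step 12
Reactants: 15 furanone PMB ether
Product: 16 (2S)-2-{(1S)-1-[(tert-butyldimethylsilyl)oxy]-2-hydroxyethyl}-2-methyl-5-(prop-1-en-2-yl)furan-3(2H)-one
Conditions: DDQ, CH2Cl2/pH 7 buffer (10:1), 0 °C
Reagents that add atoms: none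
Why: Oxidative PMB ether cleavage; the electron-poor dienone and the TBS ether are inert to DDQ.

Step 13
Reactants: 16 primary alcohol
Product: 17 (2R)-2-[(tert-butyldimethylsilyl)oxy]-2-[(2S)-2-methyl-3-oxo-5-(prop-1-en-2-yl)-2,3-dihydrofuran-2-yl]acetaldehyde (fragment A)
Conditions: DMP, NaHCO3, CH2Cl2, 0 °C → rt
Reagents that add atoms: none
Why: Dess–Martin oxidation under buffered, non-basic conditions gives the α-silyloxy aldehyde without epimerising C9.

**Fragment B**

Step 14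
Reactants: 18 (R)-but-3-ene-1,2-diol
Product: 19 (R)-3,4-bis[(triethylsilyl)oxy]but-1-ene
Conditions: TESCl, imidazole, DMF, 0 °C → rt
Reagents that add atoms: chlorotriethylsilane CC[Si](Cl)(CC)CC
Why: Bis-silylation; TES is chosen for O6 because it can later be removed beside the hindered TBS ether at O9.

Step 15
Reactants: 19 bis-TES ether
Product: 20 (R)-2-[(triethylsilyl)oxy]but-3-en-1-ol
Conditions: HF·pyridine, pyridine, THF, 0 °C
Reagents that add atoms: none
Why: Selective desilylation; the unhindered primary TES ether is cleaved much faster than the secondary allylic one.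

Step 16
Reactants: 20 mono-TES alcohol
Product: 21 (R)-2-[(triethylsilyl)oxy]but-3-enal
Conditions: DMP, NaHCO3, CH2Cl2, 0 °C; used at once
Reagents that add atoms: none
Why: Dess–Martin oxidation under neutral conditions keeps the β,γ-double bond out of conjugation and the C6 centre intact.

Step 17
Reactants: 21 aldehyde; 22 methyl propiolate
Product: 24 methyl (4R)-3-hydroxy-2-methylidene-4-[(triethylsilyl)oxy]hex-5-enoate (C3 epimers), via vinylalane 23 (not isolated)
Conditions: i-Bu2AlH, NMO, THF, 0 °C, then 22; then 21, 0 °C → rt; aq. KNaC4H4O6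
Reagents that add atoms: none
Why: Vinylalumination (hydroalumination of the propiolate, then 1,2-addition of the α-aluminoacrylate) gives the Morita–Baylis–Hillman-type adduct without amine base, so the labile aldehyde is not isomerised; the new carbinol centre is lost in the next step.

Step 18
Reactants: 24 allylic alcohol
Product: 25 methyl (2Z,4R)-2-(bromomethyl)-4-[(triethylsilyl)oxy]hexa-2,5-dienoate (fragment B)
Conditions: NBS, Me2S, CH2Cl2, 0 °C → rt
Reagents that add atoms: N-bromosuccinimide O=C1CCC(=O)N1Br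
Why: Corey–Kim-type activation of the allylic alcohol and SN2′ attack of bromide give the thermodynamically preferred (Z)-2-(bromomethyl)alk-2-enoate with C6 cis to CH2Br; C6 is untouched.

**Coupling and end game**

Step 19
Reactants: 17 aldehyde (fragment A); 25 allylic bromide (fragment B)
Product: 26 methyl (3R,4S,5S)-5-[(tert-butyldimethylsilyl)oxy]-4-hydroxy-2-methylidene-5-[(2S)-2-methyl-3-oxo-5-(prop-1-en-2-yl)-2,3-dihydrofuran-2-yl]-3-{(1R)-1-[(triethylsilyl)oxy]prop-2-en-1-yl}pentanoate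
Conditions: In powder (2 equiv), 25 (1.5 equiv), THF/H2O (2:1), rt
Reagents that add atoms: none
Why: Barbier-type carbonyl allylation: the (Z)-allylindium reacts at its γ-carbon through a closed chair (C7/C8 syn), the aldehyde face follows Felkin–Anh control by the α-silyloxy group (C8/C9 anti), and the reagent face is set by the A(1,3)-minimised C6 rotamer with the silyloxy group anti to the incoming aldehyde (C6/C7 as required for a trans lactone).

Step 20
Reactants: 26 Barbier adduct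
Product: 28 (4R,5R)-4-{(1S,2S)-2-[(tert-butyldimethylsilyl)oxy]-1-hydroxy-2-[(2S)-2-methyl-3-oxo-5-(prop-1-en-2-yl)-2,3-dihydrofuran-2-yl]ethyl}-3-methylidene-5-vinyldihydrofuran-2(3H)-one, via diol ester 27 (not isolated)
Conditions: PPTS, MeOH, 0 °C → rt; then CSA (cat.), CH2Cl2, rt
Reagents that add atoms: none
Why: Acid-catalysed methanolysis removes the TES ether (the hindered TBS ether stays) and the freed C6 hydroxyl lactonises onto the methyl ester; the trans 6,12-γ-lactone is favoured kinetically and thermodynamically over the cis 8,12-lactone from the hindered C8 hydroxyl.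

Step 21
Reactants: 28 vinyl lactone
Product: 29 (4Z,6R,7R,8S,9S,10S)-9-[(tert-butyldimethylsilyl)oxy]-8-hydroxy-1-oxo-3,10-epoxygermacra-2,4,11(13)-trien-12,6-olide
Conditions: second-generation Hoveyda–Grubbs catalyst RuCl2(H2IMes)(=CH-C6H4-2-O-i-Pr) (15 mol %), toluene (1 mM), 80 °C
Reagents that add atoms: none
Why: Ring-closing metathesis: the ruthenium carbene loads on the monosubstituted C5 vinyl group and closes onto the isopropenyl group, the oxygen-bridged nine-membered ring accepts only the Z alkene, and the electron-poor exo-methylene is a spectator.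

Step 22
Reactants: 29 macrocyclic alcohol
Product: 30 (4Z,6R,7S,8S,9S,10S)-9-[(tert-butyldimethylsilyl)oxy]-8-(methacryloyloxy)-1-oxo-3,10-epoxygermacra-2,4,11(13)-trien-12,6-olide
Conditions: methacrylic anhydride, Et3N, DMAP, CH2Cl2, 0 °C → rt
Reagents that add atoms: methacrylic anhydride CC(=C)C(=O)OC(=O)C(C)=C
Why: DMAP-catalysed acylation of the only free hydroxyl; it follows the metathesis so the methacrylate alkene cannot compete in ring closure.

Step 23
Reactants: 30 silyl ether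
Product: 31 (4Z,6R,7S,8S,9S,10S)-9-hydroxy-8-(methacryloyloxy)-1-oxo-3,10-epoxygermacra-2,4,11(13)-trien-12,6-olide
Conditions: HF·pyridine, pyridine, THF, 0 °C → rt
Reagents that add atoms: none
Why: Fluoride-mediated desilylation under mildly acidic, non-nucleophilic conditions spares both Michael acceptors and does not promote acyl migration.

Step 24
Reactants: 31 C9 alcohol
Product: 32 (4Z,6R,7S,8S,9S,10S)-9-acetoxy-8-(methacryloyloxy)-1-oxo-3,10-epoxygermacra-2,4,11(13)-trien-12,6-olide (target)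
Conditions: Ac2O, pyridine, DMAP (cat.), CH2Cl2, 0 °C
Reagents that add atoms: acetic anhydride CC(=O)OC(C)=O
Why: Fast esterification of the C9 hydroxyl with a small acylating agent completes the target before the neighbouring methacrylate can migrate.

**Compound list**
1 | 3-methylbut-2-en-1-ol | CC(C)=CCO | starting material
2 | 1-methoxy-4-{[(3-methylbut-2-en-1-yl)oxy]methyl}benzene | CC(C)=CCOCc1ccc(OC)cc1 | intermediate
3 | (2E)-4-[(4-methoxybenzyl)oxy]-2-methylbut-2-en-1-ol | OC/C(C)=C/COCc1ccc(OC)cc1 | intermediate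
4 | [(2S,3S)-3-{[(4-methoxybenzyl)oxy]methyl}-2-methyloxiran-2-yl]methanol | OC[C@]1(C)O[C@H]1COCc1ccc(OC)cc1 | intermediate
5 | [(2S,3S)-3-{[(4-methoxybenzyl)oxy]methyl}-2-methyloxiran-2-yl]methyl N-phenylcarbamate | O=C(Nc1ccccc1)OC[C@]1(C)O[C@H]1COCc1ccc(OC)cc1 | intermediate
6 | (4R)-4-{(1S)-1-hydroxy-2-[(4-methoxybenzyl)oxy]ethyl}-4-methyl-N-phenyl-1,3-dioxolan-2-imine | COc1ccc(COC[C@H](O)[C@]2(C)OC(=Nc3ccccc3)OC2)cc1 | intermediate
7 | (4R)-4-{(1S)-1-hydroxy-2-[(4-methoxybenzyl)oxy]ethyl}-4-methyl-1,3-dioxolan-2-one | COc1ccc(COC[C@H](O)[C@]2(C)OC(=O)OC2)cc1 | intermediate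
8 | (4R)-4-{(1S)-1-[(tert-butyldimethylsilyl)oxy]-2-[(4-methoxybenzyl)oxy]ethyl}-4-methyl-1,3-dioxolan-2-one | COc1ccc(COC[C@H](O[Si](C)(C)C(C)(C)C)[C@]2(C)OC(=O)OC2)cc1 | intermediate
9 | (2R,3S)-3-[(tert-butyldimethylsilyl)oxy]-4-[(4-methoxybenzyl)oxy]-2-methylbutane-1,2-diol | COc1ccc(COC[C@H](O[Si](C)(C)C(C)(C)C)[C@](C)(O)CO)cc1 | intermediate
10 | (2S,3S)-3-[(tert-butyldimethylsilyl)oxy]-2-hydroxy-4-[(4-methoxybenzyl)oxy]-2-methylbutanal | COc1ccc(COC[C@H](O[Si](C)(C)C(C)(C)C)[C@](C)(O)C=O)cc1 | intermediate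
11 | 2-methylbut-1-en-3-yne | C=C(C)C#C | starting material
12 | lithium 3-methylbut-3-en-1-yn-1-ide | C=C(C)C#C[Li] | intermediate
13 | (6R,7S)-7-[(tert-butyldimethylsilyl)oxy]-8-[(4-methoxybenzyl)oxy]-2,6-dimethyloct-1-en-3-yne-5,6-diol (C5 epimers) | COc1ccc(COC[C@H](O[Si](C)(C)C(C)(C)C)[C@](C)(O)C(O)C#CC(C)=C)cc1 | intermediate
14 | (6S,7S)-7-[(tert-butyldimethylsilyl)oxy]-6-hydroxy-8-[(4-methoxybenzyl)oxy]-2,6-dimethyloct-1-en-3-yn-5-one | COc1ccc(COC[C@H](O[Si](C)(C)C(C)(C)C)[C@](C)(O)C(=O)C#CC(C)=C)cc1 | intermediate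
15 | (2S)-2-{(1S)-1-[(tert-butyldimethylsilyl)oxy]-2-[(4-methoxybenzyl)oxy]ethyl}-2-methyl-5-(prop-1-en-2-yl)furan-3(2H)-one | COc1ccc(COC[C@H](O[Si](C)(C)C(C)(C)C)[C@]2(C)OC(C(C)=C)=CC2=O)cc1 | intermediate
16 | (2S)-2-{(1S)-1-[(tert-butyldimethylsilyl)oxy]-2-hydroxyethyl}-2-methyl-5-(prop-1-en-2-yl)furan-3(2H)-one | OC[C@H](O[Si](C)(C)C(C)(C)C)[C@]1(C)OC(C(C)=C)=CC1=O | intermediate
17 | (2R)-2-[(tert-butyldimethylsilyl)oxy]-2-[(2S)-2-methyl-3-oxo-5-(prop-1-en-2-yl)-2,3-dihydrofuran-2-yl]acetaldehyde | O=C[C@H](O[Si](C)(C)C(C)(C)C)[C@]1(C)OC(C(C)=C)=CC1=O | intermediate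
18 | (R)-but-3-ene-1,2-diol | C=C[C@@H](O)CO | starting material
19 | (R)-3,4-bis[(triethylsilyl)oxy]but-1-ene | C=C[C@@H](O[Si](CC)(CC)CC)CO[Si](CC)(CC)CC | intermediate
20 | (R)-2-[(triethylsilyl)oxy]but-3-en-1-ol | C=C[C@@H](O[Si](CC)(CC)CC)CO | intermediate
21 | (R)-2-[(triethylsilyl)oxy]but-3-enal | C=C[C@@H](O[Si](CC)(CC)CC)C=O | intermediate
22 | methyl propiolate | C#CC(=O)OC | starting material
23 | methyl 2-(diisobutylalumanyl)acrylate | C=C(C(=O)OC)[Al](CC(C)C)CC(C)C | intermediate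
24 | methyl (4R)-3-hydroxy-2-methylidene-4-[(triethylsilyl)oxy]hex-5-enoate (C3 epimers) | C=C(C(=O)OC)C(O)[C@H](O[Si](CC)(CC)CC)C=C | intermediate
25 | methyl (2Z,4R)-2-(bromomethyl)-4-[(triethylsilyl)oxy]hexa-2,5-dienoate | BrC/C(C(=O)OC)=C\[C@H](O[Si](CC)(CC)CC)C=C | intermediate
26 | methyl (3R,4S,5S)-5-[(tert-butyldimethylsilyl)oxy]-4-hydroxy-2-methylidene-5-[(2S)-2-methyl-3-oxo-5-(prop-1-en-2-yl)-2,3-dihydrofuran-2-yl]-3-{(1R)-1-[(triethylsilyl)oxy]prop-2-en-1-yl}pentanoate | O[C@@H]([C@@H](C(=C)C(=O)OC)[C@H](O[Si](CC)(CC)CC)C=C)[C@H](O[Si](C)(C)C(C)(C)C)[C@]1(C)OC(C(C)=C)=CC1=O | intermediate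
27 | methyl (3S,4S,5S)-5-[(tert-butyldimethylsilyl)oxy]-4-hydroxy-3-[(1R)-1-hydroxyprop-2-en-1-yl]-2-methylidene-5-[(2S)-2-methyl-3-oxo-5-(prop-1-en-2-yl)-2,3-dihydrofuran-2-yl]pentanoate | O[C@@H]([C@@H](C(=C)C(=O)OC)[C@H](O)C=C)[C@H](O[Si](C)(C)C(C)(C)C)[C@]1(C)OC(C(C)=C)=CC1=O | intermediate
28 | (4R,5R)-4-{(1S,2S)-2-[(tert-butyldimethylsilyl)oxy]-1-hydroxy-2-[(2S)-2-methyl-3-oxo-5-(prop-1-en-2-yl)-2,3-dihydrofuran-2-yl]ethyl}-3-methylidene-5-vinyldihydrofuran-2(3H)-one | O[C@@H]([C@H]1C(=C)C(=O)O[C@@H]1C=C)[C@H](O[Si](C)(C)C(C)(C)C)[C@]2(C)OC(C(C)=C)=CC2=O | intermediate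
29 | (4Z,6R,7R,8S,9S,10S)-9-[(tert-butyldimethylsilyl)oxy]-8-hydroxy-1-oxo-3,10-epoxygermacra-2,4,11(13)-trien-12,6-olide | O[C@H]1[C@H]2C(=C)C(=O)O[C@@H]2/C=C(/C)C2=CC(=O)[C@@](C)(O2)[C@H]1O[Si](C)(C)C(C)(C)C | intermediate
30 | (4Z,6R,7S,8S,9S,10S)-9-[(tert-butyldimethylsilyl)oxy]-8-(methacryloyloxy)-1-oxo-3,10-epoxygermacra-2,4,11(13)-trien-12,6-olide | C=C(C)C(=O)O[C@H]1[C@H]2C(=C)C(=O)O[C@@H]2/C=C(/C)C2=CC(=O)[C@@](C)(O2)[C@H]1O[Si](C)(C)C(C)(C)C | intermediate
31 | (4Z,6R,7S,8S,9S,10S)-9-hydroxy-8-(methacryloyloxy)-1-oxo-3,10-epoxygermacra-2,4,11(13)-trien-12,6-olide | C=C(C)C(=O)O[C@H]1[C@H]2C(=C)C(=O)O[C@@H]2/C=C(/C)C2=CC(=O)[C@@](C)(O2)[C@H]1O | intermediate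
32 | (4Z,6R,7S,8S,9S,10S)-9-acetoxy-8-(methacryloyloxy)-1-oxo-3,10-epoxygermacra-2,4,11(13)-trien-12,6-olide (CNP0365569.2) | C=C(C)C(=O)O[C@H]1[C@H]2C(=C)C(=O)O[C@@H]2/C=C(/C)C2=CC(=O)[C@@](C)(O2)[C@H]1OC(C)=O | target

**Step count**
Total: 24 steps. Longest linear sequence: 19 steps (steps 1–13, then 19–24). Fragment B takes 5 steps (14–18).

**Three steps most likely to fail, with fallbacks**

Step 19 (indium Barbier coupling). Two hindered partners must combine with three stereocontrol elements matched, and the face selectivity induced by C6 in an acyclic allyl metal is the least secure of them. The fallback replaces acyclic control by a cyclic reagent and corrects C8 afterwards; it sets out from 24 and comes back at 30. Treating 24 with PPTS in MeOH and then catalytic CSA removes the TES group and closes the lactone to (5R)-4-hydroxy-3-methylidene-5-vinyldihydrofuran-2(3H)-one F1. PBr3 in Et2O at 0 °C converts it by SN2′ displacement into (5R)-3-(bromomethyl)-5-vinylfuran-2(5H)-one F2. Zn dust in THF/sat. aq NH4Cl couples F2 with aldehyde 17; the ring forces attack anti to the vinyl group (C7 correct) and the closed chair of the E-locked cyclic allylzinc gives the C8 epimer of 28, lactone F3. Ring-closing metathesis as in step 21 gives the C8 epimer of 29, macrocycle F4. A Mitsunobu esterification with methacrylic acid (PPh3, DIAD, toluene, 0 °C → rt) inverts C8 and installs the ester in one operation, giving 30.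

Step 21 (ring-closing metathesis). The ring is strained, one partner is a conjugated 1,1-disubstituted alkene and the open chain C8–C9 is flexible. The fallback closes the ring on a conformationally locked template and changes the end game to a late regioselective acylation; it sets out from 28 and comes back at 31. HF·pyridine removes the TBS group of 28 to give (4R,5R)-4-{(1S,2S)-1,2-dihydroxy-2-[(2S)-2-methyl-3-oxo-5-(prop-1-en-2-yl)-2,3-dihydrofuran-2-yl]ethyl}-3-methylidene-5-vinyldihydrofuran-2(3H)-one F5. 2,2-Dimethoxypropane with PPTS gives the 8,9-acetonide F6, whose cis-dioxolane holds C7–C8–C9–C10 in the gauche turn found in the product. Metathesis under the step 21 conditions gives the macrocyclic acetonide F7. PPTS in MeOH at 40 °C liberates (4Z,6R,7R,8S,9S,10S)-8,9-dihydroxy-1-oxo-3,10-epoxygermacra-2,4,11(13)-trien-12,6-olide F8. Methacrylic anhydride with DMAP at −20 °C acylates the less hindered O8 (O9 is neopentyl-like), giving 31.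

Step 17 (vinylalumination of aldehyde 21). Aldehyde 21 is a β,γ-unsaturated α-silyloxy aldehyde that can isomerise or racemise, and the TES group can migrate in the aluminium alkoxide. The fallback uses a robust chiral-pool aldehyde and installs the vinyl group late; it sets out from 22 and comes back at 28. Vinylalane 23 made from 22 is added to commercial (R)-2,3-O-isopropylideneglyceraldehyde (O=C[C@H]1COC(C)(C)O1, from D-mannitol) to give methyl 2-{[(4R)-2,2-dimethyl-1,3-dioxolan-4-yl](hydroxy)methyl}acrylate F9. NBS/Me2S gives methyl (2Z)-2-(bromomethyl)-3-[(4S)-2,2-dimethyl-1,3-dioxolan-4-yl]acrylate F10. Indium-mediated coupling with 17 under the step 19 conditions gives the acetonide adduct F11 (same stereochemical model, dioxolane C–O anti to the aldehyde). Aqueous 80% AcOH and then catalytic CSA remove the acetonide and close the γ-lactone to the 5-(hydroxymethyl) lactone F12. TEMPO (cat.)/PhI(OAc)2 oxidises only the primary alcohol to the lactone aldehyde F13. Non-basic methylenation with Zn/CH2Br2/TiCl4 gives 28.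

**Further compounds**
F1 | step 19 | (5R)-4-hydroxy-3-methylidene-5-vinyldihydrofuran-2(3H)-one (C4 epimers) | C=C1C(O)[C@@H](C=C)OC1=O
F2 | step 19 | (5R)-3-(bromomethyl)-5-vinylfuran-2(5H)-one | BrCC1=C[C@@H](C=C)OC1=O
F3 | step 19 | (4R,5R)-4-{(1R,2S)-2-[(tert-butyldimethylsilyl)oxy]-1-hydroxy-2-[(2S)-2-methyl-3-oxo-5-(prop-1-en-2-yl)-2,3-dihydrofuran-2-yl]ethyl}-3-methylidene-5-vinyldihydrofuran-2(3H)-one | O[C@H]([C@H]1C(=C)C(=O)O[C@@H]1C=C)[C@H](O[Si](C)(C)C(C)(C)C)[C@]2(C)OC(C(C)=C)=CC2=O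
F4 | step 19 | (4Z,6R,7R,8R,9S,10S)-9-[(tert-butyldimethylsilyl)oxy]-8-hydroxy-1-oxo-3,10-epoxygermacra-2,4,11(13)-trien-12,6-olide | O[C@@H]1[C@H]2C(=C)C(=O)O[C@@H]2/C=C(/C)C2=CC(=O)[C@@](C)(O2)[C@H]1O[Si](C)(C)C(C)(C)C
F5 | step 21 | (4R,5R)-4-{(1S,2S)-1,2-dihydroxy-2-[(2S)-2-methyl-3-oxo-5-(prop-1-en-2-yl)-2,3-dihydrofuran-2-yl]ethyl}-3-methylidene-5-vinyldihydrofuran-2(3H)-one | O[C@@H]([C@H]1C(=C)C(=O)O[C@@H]1C=C)[C@H](O)[C@]2(C)OC(C(C)=C)=CC2=O
F6 | step 21 | (4S,5R)-4-{(4S,5S)-2,2-dimethyl-5-[(2S)-2-methyl-3-oxo-5-(prop-1-en-2-yl)-2,3-dihydrofuran-2-yl]-1,3-dioxolan-4-yl}-3-methylidene-5-vinyldihydrofuran-2(3H)-one | CC1(C)O[C@@H]([C@H]2C(=C)C(=O)O[C@@H]2C=C)[C@H](O1)[C@]3(C)OC(C(C)=C)=CC3=O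
F7 | step 21 | (4Z,6R,7S,8S,9S,10S)-8,9-(isopropylidenedioxy)-1-oxo-3,10-epoxygermacra-2,4,11(13)-trien-12,6-olide | CC1(C)O[C@H]2[C@H]3C(=C)C(=O)O[C@@H]3/C=C(/C)C3=CC(=O)[C@@](C)(O3)[C@H]2O1
F8 | step 21 | (4Z,6R,7R,8S,9S,10S)-8,9-dihydroxy-1-oxo-3,10-epoxygermacra-2,4,11(13)-trien-12,6-olide | O[C@H]1[C@H]2C(=C)C(=O)O[C@@H]2/C=C(/C)C2=CC(=O)[C@@](C)(O2)[C@H]1O
F9 | step 17 | methyl 2-{[(4R)-2,2-dimethyl-1,3-dioxolan-4-yl](hydroxy)methyl}acrylate (carbinol epimers) | C=C(C(=O)OC)C(O)[C@H]1COC(C)(C)O1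
F10 | step 17 | methyl (2Z)-2-(bromomethyl)-3-[(4S)-2,2-dimethyl-1,3-dioxolan-4-yl]acrylate | BrC/C(C(=O)OC)=C\[C@H]1COC(C)(C)O1
F11 | step 17 | methyl (3R,4S,5S)-5-[(tert-butyldimethylsilyl)oxy]-3-[(4S)-2,2-dimethyl-1,3-dioxolan-4-yl]-4-hydroxy-2-methylidene-5-[(2S)-2-methyl-3-oxo-5-(prop-1-en-2-yl)-2,3-dihydrofuran-2-yl]pentanoate | O[C@@H]([C@@H](C(=C)C(=O)OC)[C@H]1COC(C)(C)O1)[C@H](O[Si](C)(C)C(C)(C)C)[C@]2(C)OC(C(C)=C)=CC2=O
F12 | step 17 | (4R,5S)-4-{(1S,2S)-2-[(tert-butyldimethylsilyl)oxy]-1-hydroxy-2-[(2S)-2-methyl-3-oxo-5-(prop-1-en-2-yl)-2,3-dihydrofuran-2-yl]ethyl}-5-(hydroxymethyl)-3-methylidenedihydrofuran-2(3H)-one | O[C@@H]([C@H]1C(=C)C(=O)O[C@@H]1CO)[C@H](O[Si](C)(C)C(C)(C)C)[C@]2(C)OC(C(C)=C)=CC2=O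
F13 | step 17 | (2S,3R)-3-{(1S,2S)-2-[(tert-butyldimethylsilyl)oxy]-1-hydroxy-2-[(2S)-2-methyl-3-oxo-5-(prop-1-en-2-yl)-2,3-dihydrofuran-2-yl]ethyl}-4-methylidene-5-oxotetrahydrofuran-2-carbaldehyde | O[C@@H]([C@H]1C(=C)C(=O)O[C@@H]1C=O)[C@H](O[Si](C)(C)C(C)(C)C)[C@]2(C)OC(C(C)=C)=CC2=O
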